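The ten-membered carbocycle is treated as the perimeter of a trans-decalin: a temporary C4–C9 bond divides it into ring A (C4 to C9) and ring B (C9, C10, C1 to C4). The feature exploited is the 1,3-relationship of oxygenated C9 and C5 across that bond. A tertiary C9 alkoxide and an equatorial C5 mesylate, both antiperiplanar to C4–C9, undergo Wharton–Grob fragmentation, which in one operation cuts the shared bond, creates the C9 ketone and the E C4=C5 alkene and releases the cyclodecane with C6, C7, C8 and C10 already in place. The precursor is a carvone-derived trans-decalin with C1 dioxolane, free C9 and C10 hydroxyls, O8 PMB, O6 silyl and C5 mesylate.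

Key step: step 19

Remarks on the chemistry (assumptions, one line each):
- Numbering used throughout: ring carbons C1 (ketone), C2, C3, C4 (CHMe), C5 (2-methylbutanoate), C6 (CHOH), C7, C8 (lactone oxygen), C9 (angelate), C10 (C(Me)OH); lactone carbons C11, C12 (C=O), C13 (=CH2).
- In the bicyclic compounds 8 to 23, α is the face of the C4 methyl and β the opposite face.
- TBS = tert-butyldimethylsilyl, TBDPS = tert-butyldiphenylsilyl, PMB = 4-methoxybenzyl.
- The target SMILES encodes an (R)-2-methylbutanoate and a (Z)-2-methylbut-2-enoate (angelate); (R)-2-methylbutanoic acid and angelic acid are assumed to be commercial.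
- Dione 5 is achiral, so carvone is a carbon source only and absolute configuration is introduced in step 6; the carvone methyl oxidised in step 1 becomes C13 and the carvone =CH2 becomes C12.
- C10–OH is left free on purpose: it directs the C8 reduction (step 16), anchors the chelate in the C9 reduction (step 20) and needs no late deprotection.

Step 1
Reactants: 1 (R)-carvone
Product: 2 (R)-10-hydroxycarvone
Conditions: SeO2 (cat.), t-BuOOH, CH2Cl2, rt
Reagents that add atoms: tert-butyl hydroperoxide, CC(C)(C)OO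
Why: Catalytic SeO2 allylic oxidation (ene reaction then [2,3]-sigmatropic shift) should hydroxylate the methyl group of the electron-rich 1,1-disubstituted alkene while the conjugated ring alkene stays inert and no stereocentre is touched.

Step 2
Reactants: 2 (R)-10-hydroxycarvone
Product: 3 10-(TBDPS-oxy)carvone
Conditions: TBDPSCl, imidazole, CH2Cl2, rt
Reagents that add atoms: tert-butyl(chloro)diphenylsilane, CC(C)(C)[Si](Cl)(c1ccccc1)c1ccccc1
Why: Standard silylation of a primary allylic alcohol gives a robust ether that masks the future C13 until the last step.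

Step 3
Reactants: 3 10-(TBDPS-oxy)carvone
Product: 4 trans-epoxy ketone
Conditions: H2O2 (30% aq.), NaOH (cat.), MeOH, 0 °C
Reagents that add atoms: hydrogen peroxide, OO
Why: Weitz–Scheffer nucleophilic epoxidation of the enone, with hydroperoxide adding anti to the ring substituent, although both epoxide stereocentres are erased in step 4.

Step 4
Reactants: 4 trans-epoxy ketone
Product: 5 symmetric 1,3-dione
Conditions: Pd(PPh3)4 (cat.), 1,2-bis(diphenylphosphino)ethane (cat.), toluene, 80 °C
Reagents that add atoms: none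
Why: Isomerisation of an α,β-epoxy ketone to a 1,3-diketone catalysed by zerovalent palladium (C–O oxidative addition then β-hydride elimination) gives an achiral dione with a mirror plane through C2 and C5 of the ring.

Step 5
Reactants: 5 symmetric 1,3-dione; 6 ethyl vinyl ketone
Product: 7 cis-triketone
Conditions: Et3N (cat.), MeCN, rt
Reagents that add atoms: none
Why: Michael addition of the dione enol creates the quaternary carbon (future C4), the chain being expected to enter axially and therefore cis to the equatorial side chain, and any trans isomer is removed as the diastereomeric enedione after step 6.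

Step 6
Reactants: 7 cis-triketone
Product: 8 enedione
Conditions: L-phenylalanine (1 equiv), (1S)-(+)-10-camphorsulfonic acid (0.5 equiv), DMF, rt → 70 °C
Reagents that add atoms: none
Why: Amino acid-mediated intramolecular aldol condensation (Hajos–Parrish reaction completing the Robinson annulation) lets the enamine of the side-chain ketone choose one of the two enantiotopic ring carbonyls, which sets C4 as S by catalyst control and, through the cis relationship from step 5, C7 as R.

Step 7
Reactants: 8 enedione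
Product: 9 dienol ethyl ether
Conditions: HC(OEt)3, p-TsOH·H2O (cat.), EtOH–THF, rt
Reagents that add atoms: triethyl orthoformate, CCOC(OCC)OCC
Why: Acid-catalysed dienol ether formation is selective for the conjugated ketone over the hindered neopentyl C5 ketone (as in steroidal 3-alkoxy-3,5-dienes), which blocks enolisation at C1 and arms C8 for γ-oxidation.

Step 8
Reactants: 9 dienol ethyl ether
Product: 11 6α-hydroxy ketone, via potassium enolate 10 (not isolated)
Conditions: KN(SiMe3)2, THF, −78 °C; then 2-(phenylsulfonyl)-3-phenyloxaziridine; AcOH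
Reagents that add atoms: 2-(phenylsulfonyl)-3-phenyloxaziridine, O=S(=O)(c1ccccc1)N1OC1c1ccccc1
Why: Davis oxidation of the only possible enolate (C5=C6) should deliver oxygen trans to the adjacent C7 substituent, giving mainly the 6α-alcohol, a configuration that is corrected in step 10.

Step 9
Reactants: 11 6α-hydroxy ketone
Product: 12 6α-silyl ether
Conditions: TBSOTf, 2,6-lutidine, CH2Cl2, −78 → 0 °C
Reagents that add atoms: tert-butyldimethylsilyl trifluoromethanesulfonate, CC(C)(C)[Si](C)(C)OS(=O)(=O)C(F)(F)F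
Why: Silyl triflate silylation protects the hindered secondary α-hydroxy ketone under non-enolising conditions.

Step 10
Reactants: 12 6α-silyl ether
Product: 13 6β-silyl ether
Conditions: DBU (cat.), toluene, 50 °C
Reagents that add atoms: none
Why: Base-mediated epimerisation through the C5 enolate should give the equatorial 6β-silyl ether, because it relieves the 1,3-diaxial contact of the 6α-oxygen with the pseudo-axial C4 methyl and because reprotonation occurs trans to the C7 substituent.

Step 11
Reactants: 13 6β-silyl ether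
Product: 14 8α-hydroxy enone
Conditions: m-CPBA, THF–H2O, 0 °C
Reagents that add atoms: m-chloroperbenzoic acid, OOC(=O)c1cccc(Cl)c1; water, O
Why: Peracid oxidation of the dienol ether at its terminal carbon C8 followed by hydrolysis of the oxocarbenium ion (the steroidal 6-hydroxylation of 3-alkoxy-3,5-dienes) should outpace attack on the allyl-ether alkene and place the hydroxyl anti to the pseudo-axial C7 substituent (8α), a provisional configuration that is used in step 12 and reset in steps 15 and 16.

Step 12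
Reactants: 14 8α-hydroxy enone
Product: 15 9α,10α-epoxy ketone
Conditions: H2O2 (30% aq.), NaOH (cat.), MeOH, 0 °C
Reagents that add atoms: hydrogen peroxide, OO
Why: Weitz–Scheffer epoxidation of the tetrasubstituted enone should occur on the α face, cis to the angular methyl as with steroidal 4-en-3-ones, guided by hydrogen bonding to the 8α-hydroxyl and screened from the β face by the pseudo-axial C7 substituent.

Step 13
Reactants: 15 9α,10α-epoxy ketone
Product: 16 8α,9β,10α-triol dione
Conditions: HClO4 (aq., cat.), THF–H2O, 0 °C → rt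
Reagents that add atoms: water, O
Why: Acid-catalysed epoxide hydrolysis under the Fürst–Plattner rule should open the protonated epoxide at C9 (remote from the deactivating C1 carbonyl) with inversion from the β face, giving the trans-diaxial 9β,10α-diol and with it the trans ring fusion.

Step 14
Reactants: 16 8α,9β,10α-triol dione
Product: 17 C1 dioxolane
Conditions: 2-ethyl-2-methyl-1,3-dioxolane, p-TsOH·H2O (cat.), rt
Reagents that add atoms: 2-ethyl-2-methyl-1,3-dioxolane, CCC1(C)OCCO1
Why: Mild acid-catalysed exchange dioxolanation should take C1, which has only one fully substituted neighbour, in preference to the C5 ketone shielded by quaternary C4 and the C6 silyl ether.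

Step 15
Reactants: 17 C1 dioxolane
Product: 18 5,8-diketone
Conditions: Dess–Martin periodinane, CH2Cl2, 0 °C → rt
Reagents that add atoms: none
Why: Dess–Martin oxidation of the only secondary alcohol under neutral, non-enolising conditions erases the provisional C8 configuration without disturbing C7.

Step 16
Reactants: 18 5,8-diketone
Product: 19 5α,8β,9β,10α-tetraol
Conditions: Me4NBH(OAc)3, MeCN–AcOH, −30 → 0 °C
Reagents that add atoms: none
Why: Evans–Saksena hydroxyl-directed reduction delivers hydride intramolecularly from an acetoxyborohydride bound to a 1,3-related axial tertiary hydroxyl (C9–OH to C5 on the β face, C10–OH to C8 on the α face), so both ketones give the 1,3-anti diols with equatorial 5α- and 8β-hydroxyls.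

Step 17
Reactants: 19 5α,8β,9β,10α-tetraol
Product: 21 8-O-PMB triol, via stannylene acetal 20 (not isolated)
Conditions: Bu2SnO, toluene, reflux; then 4-MeOC6H4CH2Cl, Bu4NBr (cat.), 80 °C
Reagents that add atoms: 4-methoxybenzyl chloride, COc1ccc(CCl)cc1
Why: Stannylene-acetal monoalkylation is possible only at the cis-vicinal O8/O9 pair and occurs at its equatorial secondary oxygen, leaving the C5 hydroxyl and both tertiary hydroxyls free and giving a non-migrating ether at O8.

Step 18
Reactants: 21 8-O-PMB triol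
Product: 22 C5 mesylate
Conditions: MsCl, Et3N, CH2Cl2, 0 °C
Reagents that add atoms: methanesulfonyl chloride, CS(=O)(=O)Cl
Why: Sulfene-mediated mesylation takes the single remaining secondary hydroxyl (C5, equatorial), the tertiary C9 and C10 hydroxyls being unreactive.

Step 19
Reactants: 22 C5 mesylate
Product: 24 (E)-cyclodec-4-en-9-one, via potassium alkoxide 23 (not isolated)
Conditions: KOtBu (1.1 equiv), THF, −78 → 0 °C; then pH 7 buffer
Reagents that add atoms: none
Why: KOtBu reversibly deprotonates the tertiary hydroxyls, and the C9 alkoxide 23 pushes a lone pair into the C4–C9 σ bond, which breaks in concert with departure of the C5 mesylate; this is a concerted Wharton–Grob fragmentation of a 1,3-diol monosulfonate, the closest known case being the conversion of decalin-1,3-diol monosulfonates into (E)-cyclodecenones. No ring is closed by bond formation: the ten-membered ring is unveiled by cutting the bond shared by rings A and B, so the mode of formation is ring expansion by cleavage. No stereocentre is created; C6, C7, C8 and C10 are carried over unchanged while C4, C5 and C9 become sp2. The step needs E geometry at C4=C5 and fragmentation in preference to substitution, elimination or retro-aldol cleavage; the locked trans-fused chair–chair holds the equatorial C5–OMs bond, the C4–C9 bond and an alkoxide lone pair antiperiplanar with C3 anti to C6, so only the E alkene can form, and C4 is quaternary with no antiperiplanar hydrogen for E2. The C1 dioxolane removes the carbonyl that would allow retro-aldol scission of C9–C10, the O8 benzyl-type ether cannot migrate to the cis C9 alkoxide as a silyl group would, and the C10 alkoxide is a spectator because it has no antiperiplanar leaving group. Near-stoichiometric base at low temperature limits enolisation of the new ketone toward C8.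

Step 20
Reactants: 24 (E)-cyclodec-4-en-9-one
Product: 25 9,10-diol
Conditions: Zn(BH4)2, Et2O, −20 → 0 °C; then aq. NH4Cl
Reagents that add atoms: none
Why: Chelation-controlled reduction (Cram chelate model) should set C9 as R, because the zinc alkoxide formed at the free C10 hydroxyl holds the C9 carbonyl syn to O10 and hydride enters from the ring periphery on the side of the C10 methyl, giving the 9,10-anti diol that is also the Felkin–Anh product with respect to C8.

Step 21
Reactants: 25 9,10-diol; 26 angelic acid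
Product: 28 C9 angelate, via mixed anhydride 27 (not isolated)
Conditions: 26, 2,4,6-trichlorobenzoyl chloride, Et3N, toluene, rt; then 25, 80 °C
Reagents that add atoms: none
Why: Yamaguchi esterification through the mixed trichlorobenzoic anhydride without a nucleophilic catalyst forms (Z)-2-methylbut-2-enoates without isomerisation to the tiglate and acylates the secondary C9 hydroxyl while the tertiary C10 hydroxyl stays free.

Step 22
Reactants: 28 C9 angelate
Product: 30 5,12-diol, via bis(alkylborane) 29 (not isolated)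
Conditions: BH3·THF, THF, 0 °C; then H2O2 (30% aq.), NaHCO3, 0 °C → rt
Reagents that add atoms: hydrogen peroxide, OO
Why: Hydroboration–oxidation puts boron on the less substituted C5 and on the terminal side-chain carbon C12, and syn addition to the E alkene on its peripheral face (fixed by allylic 1,3-strain between the C4 methyl and C6, which keeps C6–H in the alkene plane and C7 inside the ring) should set C4 (R) and C5 (R) together, while the electron-poor trisubstituted angelate alkene reacts much more slowly and the C11 configuration is immaterial.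

Step 23
Reactants: 30 5,12-diol
Product: 31 5,8,12-triol
Conditions: DDQ, CH2Cl2–pH 7 buffer, 0 °C
Reagents that add atoms: none
Why: Oxidative PMB cleavage proceeds through the benzylic oxocarbenium ion, which the aqueous buffer hydrolyses before a neighbouring hydroxyl can trap it.

Step 24
Reactants: 31 5,8,12-triol
Product: 33 γ-lactone, via lactol 32 (not isolated)
Conditions: TEMPO (cat.), PhI(OAc)2, CH2Cl2, rt
Reagents that add atoms: none
Why: TEMPO/PhI(OAc)2 oxidative lactonisation oxidises the primary alcohol selectively to the aldehyde, which the cis C8 hydroxyl captures as the five-membered lactol that is oxidised on to the cis-fused γ-lactone, the trans-disposed hindered C5 hydroxyl not competing.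

Step 25
Reactants: 33 γ-lactone; 34 (R)-2-methylbutanoic acid
Product: 35 C5 2-methylbutanoate
Conditions: DCC, DMAP (cat.), CH2Cl2, rt
Reagents that add atoms: none
Why: Steglich esterification acylates the only free secondary hydroxyl (C5) without exposing the stereocentre of the acid to strong base, the tertiary C10 hydroxyl being inert.

Step 26
Reactants: 35 C5 2-methylbutanoate
Product: 36 13-hydroxy keto lactone
Conditions: HF (48% aq.), MeCN, 0 °C → rt
Reagents that add atoms: water, O
Why: Acidic fluoride cleaves both silyl ethers and the aqueous acid hydrolyses the dioxolane in one global deprotection that the esters and the lactone should tolerate.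

Step 27
Reactants: 36 13-hydroxy keto lactone
Product: 38 target CNP0226386.1, via primary mesylate 37 (not isolated)
Conditions: MsCl (1.1 equiv), Et3N (excess), CH2Cl2, −20 °C → rt
Reagents that add atoms: none
Why: Selective sulfonylation of the primary hydroxyl followed by E1cB elimination of the β-mesyloxy lactone can only give the exocyclic C11=C13 alkene, which avoids the endocyclic isomer that enolate selenenylation of a cis-fused α-methyl lactone would risk.

Compound list
1 | (R)-carvone, (5R)-2-methyl-5-(prop-1-en-2-yl)cyclohex-2-en-1-one | CC1=CC[C@H](CC1=O)C(C)=C | starting material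
2 | (R)-10-hydroxycarvone, (5R)-5-(3-hydroxyprop-1-en-2-yl)-2-methylcyclohex-2-en-1-one | CC1=CC[C@H](CC1=O)C(=C)CO | intermediate
3 | TBDPS ether of 2 | CC1=CC[C@H](CC1=O)C(=C)CO[Si](c2ccccc2)(c3ccccc3)C(C)(C)C | intermediate
4 | (1R,4R,6R)-1-methyl-4-[3-(TBDPS-oxy)prop-1-en-2-yl]-7-oxabicyclo[4.1.0]heptan-2-one, epoxide trans to the side chain | C[C@@]12O[C@@H]1C[C@H](CC2=O)C(=C)CO[Si](c3ccccc3)(c4ccccc4)C(C)(C)C | intermediate
5 | 2-methyl-5-[3-(TBDPS-oxy)prop-1-en-2-yl]cyclohexane-1,3-dione (achiral) | CC1C(=O)CC(CC1=O)C(=C)CO[Si](c2ccccc2)(c3ccccc3)C(C)(C)C | intermediate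
6 | ethyl vinyl ketone (pent-1-en-3-one) | CCC(=O)C=C | starting material
7 | 2-methyl-2-(3-oxopentyl)-5-[3-(TBDPS-oxy)prop-1-en-2-yl]cyclohexane-1,3-dione, oxopentyl chain cis to the side chain (achiral) | CCC(=O)CC[C@@]1(C)C(=O)C[C@@H](C(=C)CO[Si](c2ccccc2)(c3ccccc3)C(C)(C)C)CC1=O | intermediate
8 | bicyclic enedione: C1 and C5 ketones, C9=C10, 4α-methyl (4S), 10-methyl, 7β side chain (7R) | C1[C@@H](C(=C)CO[Si](c3ccccc3)(c4ccccc4)C(C)(C)C)CC(=O)[C@@]2(C)CCC(=O)C(C)=C12 | intermediate
9 | 1-ethoxy-1(10),8-diene of 8, C5 ketone retained | C1[C@@H](C(=C)CO[Si](c3ccccc3)(c4ccccc4)C(C)(C)C)CC(=O)[C@@]2(C)CCC(OCC)=C(C)C2=1 | intermediate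
10 | potassium C5=C6 enolate of 9 | C1[C@@H](C(=C)CO[Si](c3ccccc3)(c4ccccc4)C(C)(C)C)C=C([O-])[C@@]2(C)CCC(OCC)=C(C)C2=1.[K+] | intermediate
11 | 6α-hydroxy ketone of the dienol ether | C1[C@@H](C(=C)CO[Si](c3ccccc3)(c4ccccc4)C(C)(C)C)[C@H](O)C(=O)[C@@]2(C)CCC(OCC)=C(C)C2=1 | intermediate
12 | 6α-OTBS ether of 11 | C1[C@@H](C(=C)CO[Si](c3ccccc3)(c4ccccc4)C(C)(C)C)[C@H](O[Si](C)(C)C(C)(C)C)C(=O)[C@@]2(C)CCC(OCC)=C(C)C2=1 | intermediate
13 | 6β-OTBS epimer of 12 | C1[C@@H](C(=C)CO[Si](c3ccccc3)(c4ccccc4)C(C)(C)C)[C@@H](O[Si](C)(C)C(C)(C)C)C(=O)[C@@]2(C)CCC(OCC)=C(C)C2=1 | intermediate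
14 | 8α-hydroxy-6β-OTBS enedione (C1 and C5 ketones, C9=C10) | O[C@@H]1[C@@H](C(=C)CO[Si](c3ccccc3)(c4ccccc4)C(C)(C)C)[C@@H](O[Si](C)(C)C(C)(C)C)C(=O)[C@@]2(C)CCC(=O)C(C)=C12 | intermediate
15 | 9α,10α-epoxide of 14 | O[C@@H]1[C@@H](C(=C)CO[Si](c4ccccc4)(c5ccccc5)C(C)(C)C)[C@@H](O[Si](C)(C)C(C)(C)C)C(=O)[C@@]2(C)CCC(=O)[C@]3(C)O[C@]123 | intermediate
16 | trans-decalin-1,5-dione: 8α-OH, 9β-OH, 10α-OH, 10β-methyl, 6β-OTBS, 7β side chain, 4α-methyl | O[C@@H]1[C@@H](C(=C)CO[Si](c3ccccc3)(c4ccccc4)C(C)(C)C)[C@@H](O[Si](C)(C)C(C)(C)C)C(=O)[C@@]2(C)CCC(=O)[C@](C)(O)[C@]12O | intermediate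
17 | C1 ethylene ketal of 16 | O[C@@H]1[C@@H](C(=C)CO[Si](c4ccccc4)(c5ccccc5)C(C)(C)C)[C@@H](O[Si](C)(C)C(C)(C)C)C(=O)[C@@]2(C)CCC3(OCCO3)[C@](C)(O)[C@]12O | intermediate
18 | 5,8-diketone: C1 ketal, 9β-OH, 10α-OH | O=C1[C@@H](C(=C)CO[Si](c4ccccc4)(c5ccccc5)C(C)(C)C)[C@@H](O[Si](C)(C)C(C)(C)C)C(=O)[C@@]2(C)CCC3(OCCO3)[C@](C)(O)[C@]12O | intermediate
19 | tetraol: 5α-OH (equatorial), 8β-OH (equatorial), 9β-OH, 10α-OH, C1 ketal | O[C@H]1[C@@H](C(=C)CO[Si](c4ccccc4)(c5ccccc5)C(C)(C)C)[C@@H](O[Si](C)(C)C(C)(C)C)[C@H](O)[C@@]2(C)CCC3(OCCO3)[C@](C)(O)[C@]12O | intermediate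
20 | O8,O9-dibutylstannylene acetal of 19 | CCCC[Sn]6(CCCC)O[C@H]1[C@@H](C(=C)CO[Si](c4ccccc4)(c5ccccc5)C(C)(C)C)[C@@H](O[Si](C)(C)C(C)(C)C)[C@H](O)[C@@]2(C)CCC3(OCCO3)[C@](C)(O)[C@]12O6 | intermediate
21 | 8β-O-PMB ether: 5α-OH, 9β-OH and 10α-OH free | COc1ccc(cc1)CO[C@H]2[C@@H](C(=C)CO[Si](c5ccccc5)(c6ccccc6)C(C)(C)C)[C@@H](O[Si](C)(C)C(C)(C)C)[C@H](O)[C@@]3(C)CCC4(OCCO4)[C@](C)(O)[C@]23O | intermediate
22 | fragmentation precursor, trans-decalin: 4α-methyl, 5α-OMs (equatorial), 6β-OTBS, 7β-[3-(TBDPS-oxy)prop-1-en-2-yl] (axial), 8β-OPMB, 9β-OH (axial), 10α-OH/10β-methyl, C1 ethylene ketal | COc1ccc(cc1)CO[C@H]2[C@@H](C(=C)CO[Si](c5ccccc5)(c6ccccc6)C(C)(C)C)[C@@H](O[Si](C)(C)C(C)(C)C)[C@H](OS(C)(=O)=O)[C@@]3(C)CCC4(OCCO4)[C@](C)(O)[C@]23O | intermediate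
23 | potassium C9 alkoxide of 22 | COc1ccc(cc1)CO[C@H]2[C@@H](C(=C)CO[Si](c5ccccc5)(c6ccccc6)C(C)(C)C)[C@@H](O[Si](C)(C)C(C)(C)C)[C@H](OS(C)(=O)=O)[C@@]3(C)CCC4(OCCO4)[C@](C)(O)[C@]23[O-].[K+] | intermediate
24 | (E)-cyclodec-4-en-9-one: C1 ethylene ketal, 10-hydroxy-10-methyl, 8-OPMB, 7-side chain, 6-OTBS, 4-methyl; C6, C7, C8, C10 as in 22 | COc1ccc(cc1)CO[C@H]2[C@@H](C(=C)CO[Si](c5ccccc5)(c6ccccc6)C(C)(C)C)[C@@H](O[Si](C)(C)C(C)(C)C)/C=C(C)/CCC3(OCCO3)[C@](C)(O)C2=O | intermediate
25 | (9R)-alcohol of 24 (9,10-anti diol) | COc1ccc(cc1)CO[C@H]2[C@@H](C(=C)CO[Si](c5ccccc5)(c6ccccc6)C(C)(C)C)[C@@H](O[Si](C)(C)C(C)(C)C)/C=C(C)/CCC3(OCCO3)[C@](C)(O)[C@@H]2O | intermediate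
26 | angelic acid, (Z)-2-methylbut-2-enoic acid | C/C=C(/C)C(=O)O | starting material
27 | angelic 2,4,6-trichlorobenzoic anhydride | C/C=C(/C)C(=O)OC(=O)c1c(Cl)cc(Cl)cc1Cl | intermediate
28 | C9 angelate of 25 | COc1ccc(cc1)CO[C@H]2[C@@H](C(=C)CO[Si](c5ccccc5)(c6ccccc6)C(C)(C)C)[C@@H](O[Si](C)(C)C(C)(C)C)/C=C(C)/CCC3(OCCO3)[C@](C)(O)[C@@H]2OC(=O)/C(C)=C\C | intermediate
29 | bis(alkylborane) with boron at C5 and C12, drawn as BH2 groups, C11 unassigned | COc1ccc(cc1)CO[C@H]2[C@@H](C(CB)CO[Si](c5ccccc5)(c6ccccc6)C(C)(C)C)[C@@H](O[Si](C)(C)C(C)(C)C)[C@H](B)[C@H](C)CCC3(OCCO3)[C@](C)(O)[C@@H]2OC(=O)/C(C)=C\C | intermediate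
30 | cyclodecane 5,12-diol: (4R)-methyl, (5R)-OH, C12 primary OH, C11 epimers | COc1ccc(cc1)CO[C@H]2[C@@H](C(CO)CO[Si](c5ccccc5)(c6ccccc6)C(C)(C)C)[C@@H](O[Si](C)(C)C(C)(C)C)[C@H](O)[C@H](C)CCC3(OCCO3)[C@](C)(O)[C@@H]2OC(=O)/C(C)=C\C | intermediate
31 | 5,8,12-triol (PMB removed) | O[C@H]1[C@@H](C(CO)CO[Si](c3ccccc3)(c4ccccc4)C(C)(C)C)[C@@H](O[Si](C)(C)C(C)(C)C)[C@H](O)[C@H](C)CCC2(OCCO2)[C@](C)(O)[C@@H]1OC(=O)/C(C)=C\C | intermediate
32 | 8,12-lactol | OC1O[C@H]2[C@@H](C1CO[Si](c4ccccc4)(c5ccccc5)C(C)(C)C)[C@@H](O[Si](C)(C)C(C)(C)C)[C@H](O)[C@H](C)CCC3(OCCO3)[C@](C)(O)[C@@H]2OC(=O)/C(C)=C\C | intermediate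
33 | cis-fused 8,12-γ-lactone with C13 OTBDPS, free C5–OH | O=C1O[C@H]2[C@@H](C1CO[Si](c4ccccc4)(c5ccccc5)C(C)(C)C)[C@@H](O[Si](C)(C)C(C)(C)C)[C@H](O)[C@H](C)CCC3(OCCO3)[C@](C)(O)[C@@H]2OC(=O)/C(C)=C\C | intermediate
34 | (R)-2-methylbutanoic acid | CC[C@@H](C)C(=O)O | starting material
35 | C5 (R)-2-methylbutanoate of 33 | O=C1O[C@H]2[C@@H](C1CO[Si](c4ccccc4)(c5ccccc5)C(C)(C)C)[C@@H](O[Si](C)(C)C(C)(C)C)[C@H](OC(=O)[C@H](C)CC)[C@H](C)CCC3(OCCO3)[C@](C)(O)[C@@H]2OC(=O)/C(C)=C\C | intermediate
36 | deprotected keto lactone: C1 ketone, C6–OH, C10–OH, C13–OH | O=C1O[C@H]2[C@@H](C1CO)[C@@H](O)[C@H](OC(=O)[C@H](C)CC)[C@H](C)CCC(=O)[C@](C)(O)[C@@H]2OC(=O)/C(C)=C\C | intermediate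
37 | C13 mesylate of 36 | O=C1O[C@H]2[C@@H](C1COS(C)(=O)=O)[C@@H](O)[C@H](OC(=O)[C@H](C)CC)[C@H](C)CCC(=O)[C@](C)(O)[C@@H]2OC(=O)/C(C)=C\C | intermediate
38 | CNP0226386.1; route numbering 4R,5R,6R,7S,8S,9R,10R, ester side chain 2R, angelate Z | C=C1C(=O)O[C@H]2[C@@H]1[C@@H](O)[C@H](OC(=O)[C@H](C)CC)[C@H](C)CCC(=O)[C@](C)(O)[C@@H]2OC(=O)/C(C)=C\C | target

Total step count: 27
Longest linear sequence: 27 steps (1 to 38)

Steps most likely to fail

1. Step 19 (fragmentation). The new α-hydroxy ketone has an enolisable C8–H, so residual tert-butoxide could epimerise C8 or start an α-ketol reorganisation, and aggregation of the hindered alkoxide could slow the fragmentation so that these processes compete. Fallback without any alkoxide: starting from alcohol 21, Tf2O with 2,6-di-tert-butyl-4-methylpyridine in CH2Cl2 at −78 °C would convert the C5 hydroxyl into the C5 triflate F1, which would not be isolated. On warming, ionisation of the antiperiplanar C5–O bond, assisted by the neutral C9 hydroxyl, would cleave C4–C9 and, after proton loss to the pyridine base, give 24, where the route is rejoined.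

2. Step 22 (hydroboration). Borane could also add to or reduce the angelate, and selectivity for the peripheral face could erode if the alkene unit rotates through the ring. Fallback that separates the two alkenes by polarity: starting from 28, dimethyldioxirane (acetone, −78 °C) would epoxidise only the strained, electron-rich ring alkene on its peripheral face to give the 4,5-epoxide F2. The trivalent titanium reagent Cp2TiCl (from Cp2TiCl2 and Zn) with 1,4-cyclohexadiene would open it homolytically at the tertiary C4, and hydrogen-atom transfer from the periphery would give the C5 alcohol F3. 9-BBN, which leaves conjugated esters alone, followed by H2O2/NaHCO3 would then hydroborate the remaining 1,1-disubstituted alkene and return the route at 30.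

3. Step 13 (epoxide hydrolysis). The protonated epoxy ketone could rearrange by acyl or hydride shift, or water could attack C10, because the β-face approach to C9 is crowded by the axial C7 side chain and C10 is deactivated by the adjacent carbonyl. Fallback at the alcohol oxidation level: starting from 15, NaBH4 (MeOH, −40 °C) would reduce the C1 ketone to the epoxy alcohol F4 (C1 configuration immaterial). Aqueous HClO4 would open this 2,3-epoxy alcohol at the distal C9, as steroidal 4,5-epoxy-3-ols do, giving the tetraol F5. Dess–Martin oxidation of both secondary hydroxyls (C1 and C8) would give the triketone F6, and exchange dioxolanation of the least hindered C1 carbonyl (2-ethyl-2-methyl-1,3-dioxolane, p-TsOH) would return the route at 18, bypassing 16 and 17.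

Further compounds
F1 | step 19 | C5 triflate of 21 | COc1ccc(cc1)CO[C@H]2[C@@H](C(=C)CO[Si](c5ccccc5)(c6ccccc6)C(C)(C)C)[C@@H](O[Si](C)(C)C(C)(C)C)[C@H](OS(=O)(=O)C(F)(F)F)[C@@]3(C)CCC4(OCCO4)[C@](C)(O)[C@]23O
F2 | step 22 | 4,5-epoxide of 28, oxygen on the peripheral face | COc1ccc(cc1)CO[C@H]2[C@@H](C(=C)CO[Si](c5ccccc5)(c6ccccc6)C(C)(C)C)[C@@H](O[Si](C)(C)C(C)(C)C)[C@@H]4O[C@@]4(C)CCC3(OCCO3)[C@](C)(O)[C@@H]2OC(=O)/C(C)=C\C
F3 | step 22 | (4R,5R)-C5 alcohol with the side-chain alkene intact | COc1ccc(cc1)CO[C@H]2[C@@H](C(=C)CO[Si](c5ccccc5)(c6ccccc6)C(C)(C)C)[C@@H](O[Si](C)(C)C(C)(C)C)[C@H](O)[C@H](C)CCC3(OCCO3)[C@](C)(O)[C@@H]2OC(=O)/C(C)=C\C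
F4 | step 13 | C1 alcohol of epoxy ketone 15 | O[C@@H]1[C@@H](C(=C)CO[Si](c4ccccc4)(c5ccccc5)C(C)(C)C)[C@@H](O[Si](C)(C)C(C)(C)C)C(=O)[C@@]2(C)CCC(O)[C@]3(C)O[C@]123
F5 | step 13 | 1,8α,9β,10α-tetraol with C5 ketone | O[C@@H]1[C@@H](C(=C)CO[Si](c4ccccc4)(c5ccccc5)C(C)(C)C)[C@@H](O[Si](C)(C)C(C)(C)C)C(=O)[C@@]2(C)CCC(O)[C@](C)(O)[C@]12O
F6 | step 13 | 1,5,8-triketone with 9β,10α-diol | O=C1[C@@H](C(=C)CO[Si](c4ccccc4)(c5ccccc5)C(C)(C)C)[C@@H](O[Si](C)(C)C(C)(C)C)C(=O)[C@@]2(C)CCC(=O)[C@](C)(O)[C@]12O
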